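**Retrosynthetic overview**
1. Benzyl eicosanoate is cut mid-chain at C12–C13. A mixed Kolbe electrolysis (anodic decarboxylative radical cross-coupling) joins an octyl unit (C13–C20, from nonanoic acid) to a 12-(benzyloxy)-12-oxododecyl unit (C1–C12, from monobenzyl tridecanedioate). The two CO2H groups are traceless activators lost as CO2, and the coupling product is the target itself.
2. Enabling feature: C12 and C13 are plain, unbranched CH2 carbons in an unfunctionalised polymethylene chain, with no heteroatom, branch or π-system at C11–C14. Both are therefore accessible as primary alkyl radicals that couple rather than oxidise further. The only functional group, the C1 benzyl ester with its phenyl ring, lies eleven CH2 groups from C12.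
3. Both coupling partners come from one C22 fatty acid. Oxidative cleavage of the C13=C14 alkene of benzyl erucate gives the half-ester, with its chain ends already differentiated, plus nonanoic acid. Over the route, the two olefinic carbons are excised as CO2.
4. Benzyl erucate comes from erucic acid and benzyl bromide.
5. No ring is formed in the route. The only ring, the phenyl ring, is bought with benzyl bromide.

Key step: step 3

Remark on the chemistry: the target has no stereocentre and no stereogenic double bond, so it is achiral and the structure as drawn is the only stereoisomer. No step needs stereocontrol, and the Z-alkene of erucic acid is destroyed in step 2.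

**Step 1**
Reactants: 1 erucic acid, (Z)-docos-13-enoic acid; 2 benzyl bromide
Product: 3 benzyl (Z)-docos-13-enoate (benzyl erucate)
Conditions: K2CO3 (1.5 equiv), DMF, rt
Reagents that add atoms: none
Why: SN2 O-alkylation of the potassium carboxylate by the reactive benzylic bromide (carboxylate alkylation) runs without acid, so the C13=C14 alkene should not migrate, and no stereocentre is involved.

**Step 2**
Reactants: 3 benzyl erucate
Product: 4 13-(benzyloxy)-13-oxotridecanoic acid (monobenzyl tridecanedioate)
Conditions: OsO4 (1 mol%), Oxone (4 equiv), DMF, rt; aqueous work-up, silica filtration
Reagents that add atoms: potassium peroxymonosulfate (active salt of Oxone), [K+].[O-]S(=O)(=O)OO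
Why: Osmium-catalysed oxidative cleavage with peroxymonosulfate as terminal oxidant, a reaction type established for internal alkenes of fatty esters, should take the only alkene directly to two carboxylic acids, leave the benzyl ester and phenyl ring untouched, and give 4 together with one equivalent of nonanoic acid 5, which is kept because it is the partner of step 3; no stereocentre is formed.

**Step 3**
Reactants: 4 13-(benzyloxy)-13-oxotridecanoic acid; 5 nonanoic acid
Product: 8 benzyl eicosanoate, via octyl radical 6 (not isolated), via 12-(benzyloxy)-12-oxododecyl radical 7 (not isolated)
Conditions: undivided cell, smooth Pt anode, Pt cathode, 5 (about 5 equiv in total, the equivalent from step 2 included), KOH (5 mol% of total acid), MeOH, 45–50 °C, constant current about 0.2 A cm−2, periodic polarity reversal, stopped while the solution is still weakly acidic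
Reagents that add atoms: none
Why: At a smooth platinum anode and high current density both carboxylates lose one electron and then CO2, so that radicals 6 and 7 arise side by side in the dense layer at the electrode and combine to form the C12–C13 bond of 8, while protons are reduced to hydrogen at the cathode. The closest known reaction type is the classical mixed Kolbe chain extension of a fatty acid with a dicarboxylic acid half-ester, which is this very substrate class, and benzyl esters are established spectators in Kolbe couplings. No ring is closed and no stereocentre is created, so no mode of closure or controlling element applies. Radical coupling must win over further oxidation to cations (the Hofer–Moest pathway), and the substrates secure this because 6 and 7 are unbranched primary CH2 radicals without an α-heteroatom, α-branch or adjacent π-system. Cross- versus homo-coupling is statistical, so the cheap partner 5 is used in roughly fivefold excess to channel most of 7 into 8, and the two symmetrical dimers (a hydrocarbon and a diester) each differ from 8 by a whole ester group and should separate on a short silica column. The benzyl ester lies eleven CH2 groups from the radical centre, its unactivated phenyl ring is harder to oxidise than the adsorbed carboxylates, and the free acid still present keeps the medium weakly acidic, so methanolysis is not expected.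

**Compound list**
1 | erucic acid, (Z)-docos-13-enoic acid | CCCCCCCC/C=C\CCCCCCCCCCCC(=O)O | starting material
2 | benzyl bromide | BrCc1ccccc1 | starting material
3 | benzyl (Z)-docos-13-enoate (benzyl erucate) | CCCCCCCC/C=C\CCCCCCCCCCCC(=O)OCc1ccccc1 | intermediate
4 | 13-(benzyloxy)-13-oxotridecanoic acid | OC(=O)CCCCCCCCCCCC(=O)OCc1ccccc1 | intermediate
5 | nonanoic acid (bought; one further equivalent arises in step 2) | CCCCCCCCC(=O)O | starting material
6 | octyl radical (not isolated) | CCCCCCC[CH2] | intermediate
7 | 12-(benzyloxy)-12-oxododecyl radical (not isolated) | [CH2]CCCCCCCCCCC(=O)OCc1ccccc1 | intermediate
8 | benzyl eicosanoate (eicosanoic acid phenylmethyl ester), achiral | CCCCCCCCCCCCCCCCCCCC(=O)OCc1ccccc1 | target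

**Total step count:** 3
**Longest linear sequence:** 3 (1 → 3 → 4 → 8)

**Steps most likely to fail**

Step 3 carries the most risk.
- Homo-coupling of the ester-bearing radical may consume 4.
- A waxy film may foul the anode, so that the high-potential Kolbe regime is lost and two-electron oxidation takes over.
- The benzyl ester may undergo methanolysis if the layer at the cathode or the bulk turns basic.

The fallback sets out from 4 and comes back to the route at 8. Compound 4 is freed from 5 by bulb-to-bulb distillation. It would then be condensed with N-hydroxyphthalimide (DIC, cat. DMAP, CH2Cl2) to the redox-active ester 1-benzyl 13-(1,3-dioxoisoindolin-2-yl) tridecanedioate F1. This would be coupled under nickel catalysis (NiCl2·glyme, 2,2′-bipyridine, THF–DMF, rt) with dioctylzinc F2, prepared from commercial octylmagnesium bromide and ZnCl2. This known decarboxylative Negishi-type alkyl–alkyl coupling forms the same C12–C13 bond. It is cross-selective by design and needs neither methanol nor an anode.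

Step 2 comes next.
- The lipophilic C29 ester may dissolve poorly in DMF.
- The oxidation may stall before both carbons reach the acid level.
- The acidic bisulfate medium may slowly erode the benzyl ester.
- Sulfate or osmium residues carried forward would disturb the carboxylate layer at the anode in step 3.

The fallback sets out from 2 and comes back at 4, bypassing the cleavage altogether. Commercial tridecanedioic acid (OC(=O)CCCCCCCCCCCC(=O)O) would be mono-alkylated with one equivalent each of KHCO3 and 2 in DMF. The statistical mixture would be separated by acid–base extraction and chromatography, with unreacted diacid recycled. All of 5 is then bought. This fallback makes no compound missing from the list (F0).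

Step 1 is the least critical. The potassium soap of the C22 acid may gel or precipitate in DMF, leaving the alkylation slow and incomplete. The fallback sets out from 1 and comes back at 3, replacing O-alkylation by acyl substitution. Compound 1 would be converted with oxalyl chloride (cat. DMF, CH2Cl2) into (Z)-docos-13-enoyl chloride F3. This would then be treated with benzyl alcohol, Et3N and cat. DMAP in CH2Cl2.

**Further compounds**
F1 | step 3 | 1-benzyl 13-(1,3-dioxoisoindolin-2-yl) tridecanedioate | O=C(CCCCCCCCCCCC(=O)OCc1ccccc1)ON1C(=O)c2ccccc2C1=O
F2 | step 3 | dioctylzinc | CCCCCCCC[Zn]CCCCCCCC
F0 | step 2 | none | none
F3 | step 1 | (Z)-docos-13-enoyl chloride | CCCCCCCC/C=C\CCCCCCCCCCCC(=O)Cl
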